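(The readings were computed from invented constants.)

Take the time first: 80 min says little until you count it in half-lives of the step that uses up the substrate.

| flask | substrate | partner | temperature | remark | time |
|---|---|---|---|---|---|
| eta | 21 mM | 1 equiv | 90 °C | run made earlier |  |
| grey | 42 mM | 1.00 equiv | 90 °C |  | 80 min |
| ochre | 42 mM | 1.00 equiv | 75 °C |  | 80 min |
| red | 42 mM | 1.00 equiv | 45 °C |  | 80 min |
| green | 42 mM | 1.00 equiv | 60 °C |  | 80 min |

eta run (percent of the substrate charged)

| time / min | open intermediate / % | product / % | substrate / % |
|---|---|---|---|
| 1.33 | 62.4 | 1.8 | 36.3 |
| 4.00 | 89.1 | 7.2 | 5.3 |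
| 8.00 | 85.0 | 14.2 | 0.8 |
| 12.0 | 77.5 | 21.3 | 0.3 |
| 15.0 | 74.2 | 26.1 | 0 |

(readings scatter by 0.5 percentage points)

- the analysis behind the earlier runs scatters by 0.5 percentage points, standard deviation
- the earlier runs do not show what temperature does; that part of a forecast is a guess
- a reading or a percentage of product counts all its forms, free or not

* the flask that comes out highest in amount of open intermediate, in percent of the substrate charged, or "all alike" when all lie within 1.5 percentage points (grey / ochre / red / green / all alike)
* open intermediate at the end, in percent of the substrate charged, grey
* open intermediate at the end, in percent of the substrate charged, ochre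
* open intermediate at the end, in percent of the substrate charged, red
* open intermediate at the end, in percent of the substrate charged, green

Read the eta run. Substrate stands at 36.3% after 1.33 min, which reads as a first-order constant k = 0.762 min⁻¹ at 90 °C. Fold k and the time into N = k·t/ln 2. For grey, N = 87.9. N is the number of substrate half-lives that fit into the run, and for first-order decay the substrate left is 0.5 raised to N.

The runs show nothing about temperature, so guess: I take rates to fall by a factor of 3 per 15 °C. That gives N = 29.3 for ochre, 9.77 for green and 3.26 for red, so I reckon that red keeps 10.4% of its substrate.

Test whether N is enough. It is not: in the eta run open intermediate falls from 85.0% to 74.2% between 8.00 min and 15.0 min. Count that loss the same way, as first order at the eta charge, since the readings do not show its order. This gives M = 2.24 half-lives for grey, with the same temperature factor for the others. My reckoning, (1 − 0.5^N)·0.5^M, gives 21.2% for grey, 59.6% for ochre, 84.1% for green and 84.5% for red. Green and red lie 0.40 percentage points apart, inside the margin of 1.5 points, but red counts a smaller N than green, so my red figure leans harder on the guessed factor: pick green.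

The forecast also names green, with 21% for grey, 51% for ochre, 65% for red and 82% for green: “For temperature I guess Ea ≈ 85 kJ/mol for both steps”. Its ochre and red stand lower than mine.

The flasks give 19.5% for grey, 40.7% for ochre, 45.9% for red and 69.9% for green, so green comes out highest.

    crystals ⇌ product, rate k1*(cs1 - [product]) while solid is left; crystals form when [product] > cs1 (solubility = 25.0 mM, k = 0.150 min⁻¹)
    substrate → open intermediate (k = 0.0430 min⁻¹, Ea = 96.0 kJ mol⁻¹)
    partner → second intermediate (k = 0.150 min⁻¹, Ea = 103 kJ mol⁻¹)
    open intermediate + second intermediate → product (k = 0.160 L mol⁻¹ min⁻¹, Ea = 69.0 kJ mol⁻¹)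
    (constants at 60 °C)

In green, partner turned into second intermediate with a half-life of 4.6 min at 4.63 min and stood at 0.248% of its charge by 40.0 min, while substrate kept opening. Green then ended with 3.21% substrate, which reads as N = 4.96 against my 9.77, and at 80.0 min open intermediate was made, net, at 0.403 of the rate it was used up. A repeat of green at 35 °C ended with 81.3% substrate, N = 0.299, and 18.5% open intermediate.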